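A direct plan would reduce 3,5-dibromo-4-hydroxybenzaldehyde A1 to the benzyl alcohol A2 and ionise A2 with acid to the para-quinone methide A3. After conversion of 4-hydroxyphenylboronic acid A4 into its potassium trifluoroborate A5, A3 would benzylate A5 at the boron-bearing carbon to give the diarylmethane A6, and one bromination ortho to the free phenol of ring B would finish.
Its weakest steps would be:
- the quinone methide benzylation, because an unsubstituted quinone methide oligomerises easily and ipso-selective deborylative C–C bond formation is unproven on such a substrate;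
- the closing monobromination, because only stoichiometry would stop it at one bromine, and the di-, tri- and tetrabromides of one skeleton are hard to separate;
- the aldehyde reduction and the borate formation, two operations that form no skeletal bond.

**Strategy.** The route would not substitute any phenol. Ring B would be carried as a cyclohexane-1,3-dione mono enol ether with bromine on C2. Its C3 (oxygen), C2 (bromine) and C6 map onto C–OH, the ortho C–Br and the para carbon of ring B. An aldol condensation at C6 would bring in ring A as an arylidene. In the key step, 1,2-reduction and acid would move the carbonyl group to C3 (1,3-transposition), and the resulting 2-bromo-4-arylidenecyclohex-2-enone would tautomerise to the phenol, the aldehyde carbon ending as the CH2 bridge. The 2 + 1 bromine pattern comes from the building blocks, so the quinone methide benzylation, the boron reagent and the late bromination have no counterpart.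

Key step: step 4

Remark: the target has no stereocentre; the stereocentres and the alkene geometry that appear in the intermediates are consumed on the way and need no control.

Step 1
Reactants: 1 3-ethoxycyclohex-2-en-1-one
Product: 2 2-bromo-3-ethoxycyclohex-2-en-1-one
Conditions: NBS (1.05 equiv), CH2Cl2, 0 → 25 °C, dark
Reagents that add atoms: N-bromosuccinimide, O=C1CCC(=O)N1Br
Why: Electrophilic α-halogenation of a vinylogous ester should take place at C2, the only carbon activated by the enol ether, with the oxocarbenium ion losing the C2 proton to succinimide anion and the acid-free, dark conditions sparing the enol ether and the allylic positions.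

Step 2
Reactants: 3 3,5-dibromo-4-hydroxybenzaldehyde
Product: 4 3,5-dibromo-4-(methoxymethoxy)benzaldehyde
Conditions: MOMCl (1.5 equiv), iPr2NEt (2.0 equiv), CH2Cl2, 0 → 25 °C
Reagents that add atoms: chloromethyl methyl ether, COCCl
Why: O-Alkylation of the phenoxide (methoxymethyl ether protection) masks the acidic phenol, which would otherwise quench the enolate of step 3 and deactivate the aldehyde, with a group that is stable to base and hydride and falls off in the acid of step 4.

Step 3
Reactants: 2 2-bromo-3-ethoxycyclohex-2-en-1-one; 4 3,5-dibromo-4-(methoxymethoxy)benzaldehyde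
Product: 8 (6E)-2-bromo-6-{[3,5-dibromo-4-(methoxymethoxy)phenyl]methylidene}-3-ethoxycyclohex-2-en-1-one, via lithium dienolate 5 (not isolated), via lithium aldolate 6 (not isolated), via aldol mesylate 7 (not isolated)
Conditions: LiN(iPr)2 (1.1 equiv), THF, −78 °C, 2 then 4; MsCl (1.5 equiv), −78 → 0 °C; DBU (3.0 equiv), 0 → 25 °C
Reagents that add atoms: none
Why: In this directed aldol condensation (aldol addition, mesylation, E1cB elimination), kinetic deprotonation of a 3-alkoxycyclohexenone should occur at C6, the dienolate should add to the non-enolisable aldehyde, and loss of methanesulfonate should give the conjugated arylidene, expected as the E isomer.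

Step 4
Reactants: 8 (6E)-2-bromo-6-{[3,5-dibromo-4-(methoxymethoxy)phenyl]methylidene}-3-ethoxycyclohex-2-en-1-one
Product: 12 2,6-dibromo-4-[(3-bromo-4-hydroxyphenyl)methyl]phenol, via allylic alcohol 9 (not isolated), via transposed dienone 10 (not isolated), via methoxymethyl ether 11 (not isolated)
Conditions: NaBH4 (1.5 equiv), CeCl3·7H2O (1.2 equiv), MeOH/THF 3:1, −20 → 0 °C; then 3 M aq HCl (to about 1 M), 25 °C, 1 h, then 65 °C
Reagents that add atoms: water, O
Why: Luche 1,2-reduction should give the doubly allylic alcohol 9; acid ionises it to a cation held mainly as the ethoxy-substituted oxocarbenium ion, water adds at that carbon and ethanol leaves (Stork–Danheiser 1,3-carbonyl transposition), so that the carbonyl group moves to the old C3 and dienone 10 results. Dienone 10 is a non-aromatic tautomer of a para-benzylphenol: acid-catalysed enolisation towards C6, protonation of the exocyclic carbon to an arenium ion and loss of the C5 proton (isoaromatisation of an alkylidenecyclohexenone, driven by the aromatic stabilisation of ring B) should give 11, from which the same acid removes the methoxymethyl group by methanolysis. No ring is closed, since the carbocycle of ring B is present from compound 1 and is only aromatised here, and no stereocentre is formed, the one of 9 being destroyed. The regiochemistry follows from the atom map and not from a selective substitution: the enol ether carbon becomes C–OH, the brominated carbon next to it stays ortho, the old C6 becomes the para carbon and the aldehyde carbon becomes the CH2 bridge. The selectivities needed are 1,2-addition of hydride, secured by CeCl3, and retention of the bromine, secured because it sits on an sp2 carbon throughout and 10 already has the oxidation level of the phenol, so that no HBr has to be lost; capture of the cation at its benzylic end is reversible and leads back to 10. The closest known reaction types are the reductive transposition of 6-substituted 2-halo-3-alkoxycyclohex-2-enones and the acid-mediated isomerisation of arylidenecyclohexenones to benzylphenols.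

**Compound list**
1 | 3-ethoxycyclohex-2-en-1-one | CCOC1=CC(=O)CCC1 | starting material
2 | 2-bromo-3-ethoxycyclohex-2-en-1-one | CCOC1=C(Br)C(=O)CCC1 | intermediate
3 | 3,5-dibromo-4-hydroxybenzaldehyde | O=Cc1cc(Br)c(O)c(Br)c1 | starting material
4 | 3,5-dibromo-4-(methoxymethoxy)benzaldehyde | COCOc1c(Br)cc(C=O)cc1Br | intermediate
5 | lithium 6-bromo-5-ethoxycyclohexa-1,5-dien-1-olate | [Li+].CCOC1=C(Br)C([O-])=CCC1 | intermediate
6 | lithium (3-bromo-4-ethoxy-2-oxocyclohex-3-en-1-yl)[3,5-dibromo-4-(methoxymethoxy)phenyl]methanolate (mixture of diastereomers) | [Li+].CCOC1=C(Br)C(=O)C(CC1)C([O-])c1cc(Br)c(OCOC)c(Br)c1 | intermediate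
7 | (3-bromo-4-ethoxy-2-oxocyclohex-3-en-1-yl)[3,5-dibromo-4-(methoxymethoxy)phenyl]methyl methanesulfonate (mixture of diastereomers) | CCOC1=C(Br)C(=O)C(CC1)C(OS(C)(=O)=O)c1cc(Br)c(OCOC)c(Br)c1 | intermediate
8 | (6E)-2-bromo-6-{[3,5-dibromo-4-(methoxymethoxy)phenyl]methylidene}-3-ethoxycyclohex-2-en-1-one | CCOC1=C(Br)C(=O)/C(CC1)=C/c1cc(Br)c(OCOC)c(Br)c1 | intermediate
9 | (6E)-2-bromo-6-{[3,5-dibromo-4-(methoxymethoxy)phenyl]methylidene}-3-ethoxycyclohex-2-en-1-ol (racemic) | CCOC1=C(Br)C(O)/C(CC1)=C/c1cc(Br)c(OCOC)c(Br)c1 | intermediate
10 | (4E)-2-bromo-4-{[3,5-dibromo-4-(methoxymethoxy)phenyl]methylidene}cyclohex-2-en-1-one | O=C1CC/C(=C\c2cc(Br)c(OCOC)c(Br)c2)C=C1Br | intermediate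
11 | 2-bromo-4-{[3,5-dibromo-4-(methoxymethoxy)phenyl]methyl}phenol | COCOc1c(Br)cc(Cc2ccc(O)c(Br)c2)cc1Br | intermediate
12 | 2,6-dibromo-4-[(3-bromo-4-hydroxyphenyl)methyl]phenol | Oc1ccc(Cc2cc(Br)c(O)c(Br)c2)cc1Br | target

Total step count: 4. Longest linear sequence: 3 steps (steps 1, 3, 4 from 1, or steps 2, 3, 4 from 3).

**Steps most likely to fail**

Step 4. Hydride may add in the conjugate sense to the arylidene enone, or dienone 10 may be lost to solvent addition and oligomerisation faster than it tautomerises. The fallback sets out from 8 and takes the last unsaturation of ring B from an oxidant instead of the exocyclic alkene. Conjugate reduction of the arylidene C=C with [(Ph3P)CuH]6 (toluene, 25 °C) would give 2-bromo-6-{[3,5-dibromo-4-(methoxymethoxy)phenyl]methyl}-3-ethoxycyclohex-2-en-1-one F1. NaBH4/CeCl3·7H2O would reduce F1 to 2-bromo-6-{[3,5-dibromo-4-(methoxymethoxy)phenyl]methyl}-3-ethoxycyclohex-2-en-1-ol F2, which brief cold 1 M HCl would transpose to 2-bromo-4-{[3,5-dibromo-4-(methoxymethoxy)phenyl]methyl}cyclohex-2-en-1-one F3. Dehydrogenation of F3 with DDQ (1.0 equiv, dioxane, 80 °C) would give 2-bromo-4-{[3,5-dibromo-4-(methoxymethoxy)phenyl]methyl}cyclohexa-2,5-dien-1-one F4, and tautomerisation of F4 would return to the route at 11, which the acid methanolysis of step 4 converts into 12.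

Step 3. The brominated dienolate 5 may decompose, or equilibrate by proton transfer to the γ-dienolate, before it adds to the aldehyde. The fallback sets out from 1 and 4 and changes the order of bond formation and bromination. The bromine-free dienolate lithium 5-ethoxycyclohexa-1,5-dien-1-olate F5, from 1 and LiN(iPr)2, would add to 4 to give lithium [3,5-dibromo-4-(methoxymethoxy)phenyl](4-ethoxy-2-oxocyclohex-3-en-1-yl)methanolate F6. MsCl would convert F6 into [3,5-dibromo-4-(methoxymethoxy)phenyl](4-ethoxy-2-oxocyclohex-3-en-1-yl)methyl methanesulfonate F7, and DBU would eliminate F7 to (6E)-6-{[3,5-dibromo-4-(methoxymethoxy)phenyl]methylidene}-3-ethoxycyclohex-2-en-1-one F8. NBS (CH2Cl2, 0 °C) would then brominate the enol ether α-carbon C2 of F8 and return to the route at 8. Step 1 and compound 2 would then not be needed.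

Step 1. Bromination may also occur at the allylic C4 and C6 positions or a second time, and traces of HBr may cleave the enol ether. The fallback sets out from 1 and brominates at the dione stage. Hydrolysis (1 M HCl, 25 °C) would give cyclohexane-1,3-dione F9, whose carbon between the two carbonyl groups is the only nucleophilic site. Bromination (NBS, water, 0 °C) would give 2-bromocyclohexane-1,3-dione F10. Acid-catalysed enol etherification (EtOH, cat. TsOH, toluene, water removal) would return to the route at 2; the symmetry of F10 makes its two carbonyl groups equivalent.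

**Further compounds**
F1 | step 4 | 2-bromo-6-{[3,5-dibromo-4-(methoxymethoxy)phenyl]methyl}-3-ethoxycyclohex-2-en-1-one (racemic) | CCOC1=C(Br)C(=O)C(CC1)Cc1cc(Br)c(OCOC)c(Br)c1
F2 | step 4 | 2-bromo-6-{[3,5-dibromo-4-(methoxymethoxy)phenyl]methyl}-3-ethoxycyclohex-2-en-1-ol (mixture of diastereomers) | CCOC1=C(Br)C(O)C(CC1)Cc1cc(Br)c(OCOC)c(Br)c1
F3 | step 4 | 2-bromo-4-{[3,5-dibromo-4-(methoxymethoxy)phenyl]methyl}cyclohex-2-en-1-one (racemic) | O=C1CCC(Cc2cc(Br)c(OCOC)c(Br)c2)C=C1Br
F4 | step 4 | 2-bromo-4-{[3,5-dibromo-4-(methoxymethoxy)phenyl]methyl}cyclohexa-2,5-dien-1-one (racemic) | O=C1C=CC(Cc2cc(Br)c(OCOC)c(Br)c2)C=C1Br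
F5 | step 3 | lithium 5-ethoxycyclohexa-1,5-dien-1-olate | [Li+].CCOC1=CC([O-])=CCC1
F6 | step 3 | lithium [3,5-dibromo-4-(methoxymethoxy)phenyl](4-ethoxy-2-oxocyclohex-3-en-1-yl)methanolate (mixture of diastereomers) | [Li+].CCOC1=CC(=O)C(CC1)C([O-])c1cc(Br)c(OCOC)c(Br)c1
F7 | step 3 | [3,5-dibromo-4-(methoxymethoxy)phenyl](4-ethoxy-2-oxocyclohex-3-en-1-yl)methyl methanesulfonate (mixture of diastereomers) | CCOC1=CC(=O)C(CC1)C(OS(C)(=O)=O)c1cc(Br)c(OCOC)c(Br)c1
F8 | step 3 | (6E)-6-{[3,5-dibromo-4-(methoxymethoxy)phenyl]methylidene}-3-ethoxycyclohex-2-en-1-one | CCOC1=CC(=O)/C(CC1)=C/c1cc(Br)c(OCOC)c(Br)c1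
F9 | step 1 | cyclohexane-1,3-dione | O=C1CCCC(=O)C1
F10 | step 1 | 2-bromocyclohexane-1,3-dione | O=C1CCCC(=O)C1Br
A1 | direct plan | 3,5-dibromo-4-hydroxybenzaldehyde | O=Cc1cc(Br)c(O)c(Br)c1
A2 | direct plan | 2,6-dibromo-4-(hydroxymethyl)phenol | OCc1cc(Br)c(O)c(Br)c1
A3 | direct plan | 2,6-dibromo-4-methylidenecyclohexa-2,5-dien-1-one | C=C1C=C(Br)C(=O)C(Br)=C1
A4 | direct plan | 4-hydroxyphenylboronic acid | OB(O)c1ccc(O)cc1
A5 | direct plan | potassium trifluoro(4-hydroxyphenyl)borate | [K+].F[B-](F)(F)c1ccc(O)cc1
A6 | direct plan | 2,6-dibromo-4-[(4-hydroxyphenyl)methyl]phenol | Oc1ccc(Cc2cc(Br)c(O)c(Br)c2)cc1
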